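## Structural features

The target is a heptahydroxylated phlorotannin and has no stereocentre. Its core is a dibenzo-1,4-dioxin (benzene ring B, dioxin ring C, benzene ring D); ring D is fused through a furan (ring E) to a further benzene ring F, and ring B carries a 3,5-dihydroxyphenoxy group (ring A). Positional labels used throughout: on ring B, B1 bears the oxygen to ring A, B2 and B4 bear hydroxyls, B3 is the only C–H, B5 and B6 bear the dioxin oxygens; on ring D, D1 bears the dioxin oxygen shared with B6, D2 a hydroxyl, D3 is C–H, D4 bears the furan oxygen, D5 the furan C–C bond and D6 the dioxin oxygen shared with B5; on ring F, F1 bears the furan oxygen, F3 and F5 hydroxyls, and F6 the bond to D5. Ring B is pentaoxygenated and ring D tetraoxygenated, so both dioxin oxygens are diaryl ether oxygens flanked by substituents on all four ortho positions. The free polyphenol is easily oxidised, so all seven hydroxyls travel as methyl ethers to the last step; while the aryl iodide and aryl sulfonate of the intermediates are present, zerovalent palladium, hot Ullmann coupling with monovalent copper, hydrogenolysis and hot nucleophilic base are excluded. The real difficulty is making the two hindered dioxin C–O bonds while telling apart near-identical sites: D3 from D5, and the three contiguous oxygens at B1, B6 and B5. The key step uses the fact that D5 and D6 are neighbours: an aryne across D5–D6 can be reached by the B5 oxygen, tethered through B6–O–D1, only at D6, and the carbanion left at D5 can take up iodine for the later furan C–C bond.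

## Logic of the disconnections

30 to 29: the seven O–CH3 bonds are cut. Free phenols would interfere with every basic or metal-mediated step, so they are unmasked last. The forward step must cleave seven methyl ethers without touching diaryl ether, dioxin or furan C–O bonds.

29 to 28: the D5–F6 C–C bond of ring E is cut. With the D4–O–F1 oxygen already in place this is a five-membered closure onto the aryl iodide, and the two ortho C–H positions of ring F in 28 are equivalent. The forward step needs a palladium-catalysed C–H arylation that tolerates a crowded bay region.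

28 to 26 and 27: the D4–O–F1 bond is cut. 27 delivers ring F whole with both of its oxygens, which removes an entire arene in one cut. The forward step must etherify the D4 hydroxyl at room temperature without a low-valent metal, so that the neighbouring C–I bond survives.

26 to 25: the O–benzyl bond is cut. The D4 oxygen must be masked during the Grignard step and be the only free hydroxyl afterwards. Removal must not reduce the C–I bond.

25 to 21: the B5–O–D6 bond of ring C is cut, with the iodine at D5 kept. This is the second of the two hindered dioxin ether bonds, and an intramolecular aryne capture makes it without a metal catalyst while returning the D5 handle. The precursor must have one acidic proton only (B5–OH) and an ortho-iodoaryl sulfonate on ring D.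

21 to 12 and 19: the B1–O–ring A bond is cut. The two hydroxyls of 12 (B1 and B5) are equivalent, so no protecting group is needed to tell them apart, and 19 releases 20, which reacts even with a doubly flanked phenoxide. The forward step must stop at mono-arylation.

12 to 10: the B1–O and B5–O bonds are traced back to two C–CHO bonds. The formyl groups are what allows the next cut, and are then turned into oxygen. The oxidation must spare the aryl iodide and the sulfonate.

10 to 7 and 9: the B6–O–D1 bond, the other tetra-ortho-substituted ether, is cut. This separates rings B and D into two simple benzene units. Fluoride displacement is chosen over a hot copper-catalysed coupling because 7 already carries iodine; the hindered phenoxide must react below the temperature at which the sulfonate suffers.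

9 to 8: two aryl–CHO bonds are cut. Both formyl groups must enter next to fluorine.

7 to 5 to 3 to 2 to 1 (with 4): the D1–O bond (from the formyl carbon), the O–S bond, the C–I bond and the O–benzyl bond are cut in turn. The salicylaldehyde pattern of 1 distinguishes the ring D oxygens, and its chelated hydroxyl steers iodine to D5 before any other electron-rich ring is present.

19 to 17 to 14 to 13: the O–triflyl, C–Si and O–carbamoyl bonds are cut, giving the aryne precursor from the parent phenol by carbamate-directed metalation.

## Other disconnections considered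

Alternative 1: The cut runs through ring B itself: two of its C–C bonds are disconnected so that four carbons come from a squarate unit and two from an enol ether. In the forward direction the racemic cyclobutenone A2 is heated; 4π electrocyclic opening gives a dienylketene, and 6π closure with enolisation gives the hydroquinone A1 (Moore-type rearrangement).
- In its favour: all five oxygens and the single C–H of ring B are placed with full regiocontrol by a reagent-free thermal cascade. As a single step it rests on firmer precedent than the key step chosen here, and on that point it is the better.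
- Against it: whichever way A1 is laid onto ring B, two of the three oxygens that must become diaryl ethers (B1, B5, B6) carry isopropyl groups. Most of the five oxygens would have to be re-differentiated, and neither hindered bond of ring C is addressed.
- Comparison: in the chosen plan ring B arrives in one step (8 to 9) with its oxygens distinguished by origin (fluorine, two formyl groups, two methoxy groups). The ring synthesis would cost at least four more steps and leaves the structural problem that matters untouched.

Alternative 2: The cut removes ring A by disconnecting two of its C–C bonds, leaving the B1 oxygen as the nitrovinyl ether A4 and the 1,1-dialkoxy-3-silyloxy diene A5. In the forward direction a polarity-matched Diels–Alder addition is followed by loss of HNO2 and of the ketal and silyl groups, which aromatises the adduct to A3. By a count of its oxygens A3 carries six O-methyl groups and is therefore treated as the hexa-O-methyl ether with one ring A hydroxyl free.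
- In its favour: no aryl electrophile has to approach the doubly flanked B1 oxygen, the ring A pattern follows from A5, and only one hydroxyl is present. Nothing is lost to statistics, which is a real advantage over step 11.
- Against it: it acts at the very end and presupposes the complete B–C–D–E–F core with B1–OH alone free. It therefore solves the easiest bond of the molecule, which an aryne should form at room temperature. A4 must be made from an electron-rich hindered phenol and must survive.
- Comparison: vinyl ether formation, cycloaddition and aromatisation are three operations where step 11 is one. The differentiated ring A hydroxyl of A3 brings no gain after global demethylation, so the outcome is equal there. On mechanism both are sound.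

Alternative 3: The cut dismantles ring F: four C–C bonds are disconnected, leaving a benzofuran (rings D and E) with a diazoketone at the furan 2-position, A7, and the silyl ynol ether A8. In the forward direction a Wolff rearrangement gives a ketene, [2+2] addition to A8 gives a cyclobutenone, and 4π opening with 6π closure onto furan C3 gives A6 (Danheiser benzannulation). A6 carries five O-methyl groups and is treated as the penta-O-methyl ether with one ring F hydroxyl free and the other silylated.
- In its favour: the crowded bay-region C–C bond is made by a pericyclic closure and not by a palladium-mediated C–H arylation. That is the better solution if bay strain slows step 15. The two ring F oxygens also emerge differentiated.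
- Against it: ring F is a symmetrical unit that 27 delivers intact, so atom-by-atom construction is unnecessary. A7 needs a carbon substituent at D5 and a preformed furan, which does not fit the iodide that the aryne capture leaves at D5. Irradiating a diazoketone among six electron-rich aryl ethers invites carbene side reactions.
- Comparison: from 26 the benzannulation route needs at least two more operations than steps 14 and 15 together. The chosen plan is better on convergence and step economy; the alternative is better on independence from palladium chemistry.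

Key step: step 12

Remark: 2,4-dihydroxy-6-methoxybenzaldehyde, 1-fluoro-3,5-dimethoxybenzene, 3,5-dimethoxyphenol, 3,5-dimethoxyphenylboronic acid and 4-chlorobenzenesulfonyl chloride are taken as catalogue compounds. The benzyl ether and the 4-chlorobenzenesulfonate of the key-step precursor fit the route: both should survive every step up to 12, and the benzyl group can be removed without touching the C–I bond.

## Steps

Step 1
Reactants: 1 2,4-dihydroxy-6-methoxybenzaldehyde
Product: 2 4-(benzyloxy)-2-hydroxy-6-methoxybenzaldehyde
Conditions: BnBr (1.05 equiv), NaHCO3, KI (cat.), MeCN, 60 °C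
Reagents that add atoms: benzyl bromide, BrCc1ccccc1
Why: Williamson etherification; the 2-hydroxyl is held in a hydrogen bond to the aldehyde, so the more acidic 4-hydroxyl should be alkylated selectively by a weak base.

Step 2
Reactants: 2 4-(benzyloxy)-2-hydroxy-6-methoxybenzaldehyde
Product: 3 4-(benzyloxy)-2-hydroxy-3-iodo-6-methoxybenzaldehyde
Conditions: BnNMe3ICl2, NaHCO3, CH2Cl2–MeOH, rt
Reagents that add atoms: benzyltrimethylammonium dichloroiodate, C[N+](C)(C)Cc1ccccc1.Cl[I-]Cl
Why: Electrophilic aromatic iodination; the chelated phenol should direct to its free ortho position (the future D5), as is usual for 2-hydroxy-4,6-dialkoxy aryl carbonyl compounds, and doing it here fixes D5 against D3 before any other electron-rich ring is present.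

Step 3
Reactants: 3 4-(benzyloxy)-2-hydroxy-3-iodo-6-methoxybenzaldehyde; 4 4-chlorobenzenesulfonyl chloride
Product: 5 3-(benzyloxy)-6-formyl-2-iodo-5-methoxyphenyl 4-chlorobenzenesulfonate
Conditions: Et3N, DMAP (cat.), CH2Cl2, 0 °C to rt
Reagents that add atoms: none
Why: O-Sulfonylation of a phenol with nucleophilic catalysis; the only hydroxyl becomes the leaving group that later triggers aryne formation.

Step 4
Reactants: 5 3-(benzyloxy)-6-formyl-2-iodo-5-methoxyphenyl 4-chlorobenzenesulfonate
Product: 7 3-(benzyloxy)-6-hydroxy-2-iodo-5-methoxyphenyl 4-chlorobenzenesulfonate, via aryl formate 6 (not isolated)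
Conditions: mCPBA, CH2Cl2, 0 °C to rt; then Et3N, MeOH, rt
Reagents that add atoms: 3-chloroperbenzoic acid, O=C(OO)c1cccc(Cl)c1
Why: Baeyer–Villiger (Dakin-type) oxidation; the aryl group with ortho-methoxy and para-benzyloxy donors migrates, and mild methanolysis of the formate should free the D1 phenol without touching the aryl sulfonate.

Step 5
Reactants: 8 1-fluoro-3,5-dimethoxybenzene
Product: 9 2-fluoro-4,6-dimethoxybenzene-1,3-dicarbaldehyde
Conditions: Cl2CHOMe (5 equiv), TiCl4 (5 equiv), CH2Cl2, 0 °C to reflux; then ice-cold aq. HCl
Reagents that add atoms: dichloromethyl methyl ether, COC(Cl)Cl; water, O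
Why: Twofold Rieche formylation (electrophilic aromatic substitution); each formyl group should enter para to one methoxy and ortho to the other, beside the small fluorine, rather than between the two methoxy groups, and any mono-aldehyde can be resubmitted.

Step 6
Reactants: 7 3-(benzyloxy)-6-hydroxy-2-iodo-5-methoxyphenyl 4-chlorobenzenesulfonate; 9 2-fluoro-4,6-dimethoxybenzene-1,3-dicarbaldehyde
Product: 10 3-(benzyloxy)-6-(2,6-diformyl-3,5-dimethoxyphenoxy)-2-iodo-5-methoxyphenyl 4-chlorobenzenesulfonate
Conditions: K2CO3, DMF, 60 °C
Reagents that add atoms: none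
Why: Nucleophilic aromatic substitution by addition–elimination; the fluorine is activated by two ortho formyl groups, the reaction is little affected by ortho substituents, and it spares the aryl iodide that a hot Ullmann coupling with monovalent copper would attack.

Step 7
Reactants: 10 3-(benzyloxy)-6-(2,6-diformyl-3,5-dimethoxyphenoxy)-2-iodo-5-methoxyphenyl 4-chlorobenzenesulfonate
Product: 12 3-(benzyloxy)-6-(2,6-dihydroxy-3,5-dimethoxyphenoxy)-2-iodo-5-methoxyphenyl 4-chlorobenzenesulfonate, via bis-formate 11 (not isolated)
Conditions: mCPBA (3 equiv), CH2Cl2, 0 °C to rt; then Et3N, MeOH, rt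
Reagents that add atoms: 3-chloroperbenzoic acid, O=C(OO)c1cccc(Cl)c1
Why: Twofold Baeyer–Villiger (Dakin-type) oxidation of 2,4,6-trioxygenated benzaldehydes, for which aryl migration is reliable; methanolysis should give the diol whose B1 and B5 hydroxyls are equivalent.

Step 8
Reactants: 13 3,5-dimethoxyphenol
Product: 14 3,5-dimethoxyphenyl isopropylcarbamate
Conditions: iPrNCO, Et3N (cat.), CH2Cl2, rt
Reagents that add atoms: isopropyl isocyanate, CC(C)N=C=O
Why: Carbamoylation of a phenol by addition to an isocyanate; it installs a strong, later removable directing group.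

Step 9
Reactants: 14 3,5-dimethoxyphenyl isopropylcarbamate
Product: 17 3,5-dimethoxy-2-(trimethylsilyl)phenyl isopropylcarbamate, via N-silyl carbamate 15 (not isolated), via N-silyl C-silyl carbamate 16 (not isolated)
Conditions: TBSOTf, TMEDA, Et2O, 0 °C to rt; n-BuLi, TMEDA, −78 °C; TMSCl, −78 °C to rt; aq. NaHSO4
Reagents that add atoms: chlorotrimethylsilane, C[Si](C)(C)Cl
Why: Directed ortho-metalation of an aryl O-carbamate, N-silylated in the flask, followed by C-silylation; the carbamate outranks methoxy as directing group and its two ortho positions are equivalent, so one regioisomer is expected.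

Step 10
Reactants: 17 3,5-dimethoxy-2-(trimethylsilyl)phenyl isopropylcarbamate
Product: 19 3,5-dimethoxy-2-(trimethylsilyl)phenyl trifluoromethanesulfonate, via silyl phenol 18 (not isolated)
Conditions: Et2NH, DBU, MeCN, 40 °C; then PhNTf2, rt
Reagents that add atoms: N-phenylbis(trifluoromethanesulfonimide), O=S(=O)(N(c1ccccc1)S(=O)(=O)C(F)(F)F)C(F)(F)F
Why: Base-induced cleavage of the N-monosubstituted carbamate (elimination to the isocyanate, trapped by Et2NH) and O-triflation of the phenoxide in one flask, the standard last stage of a 2-silylaryl triflate synthesis.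

Step 11
Reactants: 12 3-(benzyloxy)-6-(2,6-dihydroxy-3,5-dimethoxyphenoxy)-2-iodo-5-methoxyphenyl 4-chlorobenzenesulfonate; 19 3,5-dimethoxy-2-(trimethylsilyl)phenyl trifluoromethanesulfonate
Product: 21 3-(benzyloxy)-6-[2-(3,5-dimethoxyphenoxy)-6-hydroxy-3,5-dimethoxyphenoxy]-2-iodo-5-methoxyphenyl 4-chlorobenzenesulfonate, via 3,5-dimethoxybenzyne 20 (not isolated)
Conditions: 19 (0.9 equiv), CsF, MeCN, rt
Reagents that add atoms: none
Why: Fluoride-induced aryne generation from a 2-silylaryl triflate and O-arylation of a phenol; the phenoxide adds to the aryne carbon remote from the neighbouring methoxy group, giving the 3,5-dimethoxyphenyl ether. Because both hydroxyls of 12 are equivalent, a single mono-ether is expected when 19 is the limiting reagent, and unreacted 12 is recycled.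

Step 12
Reactants: 21 3-(benzyloxy)-6-[2-(3,5-dimethoxyphenoxy)-6-hydroxy-3,5-dimethoxyphenoxy]-2-iodo-5-methoxyphenyl 4-chlorobenzenesulfonate
Product: 25 7-(benzyloxy)-1-(3,5-dimethoxyphenoxy)-6-iodo-2,4,9-trimethoxydibenzo[b,e][1,4]dioxine, via bis-magnesiated sulfonate 22 (not isolated), via ring D aryne 23 (not isolated), via dioxin arylmagnesium chloride 24 (not isolated)
Conditions: iPrMgCl·LiCl (2.0 equiv), THF, −78 to 0 °C; then I2, −78 °C to rt
Reagents that add atoms: iodine, II
Why: Proposed new method: the first equivalent of iPrMgCl·LiCl deprotonates the B5 phenol and the second performs iodine–magnesium exchange at D5, which the flanking sulfonate and benzyloxy groups should accelerate, giving 22. On warming, the 2-magnesiated aryl sulfonate expels 4-chlorobenzenesulfonate to give the D5–D6 aryne 23. The tethered B5 magnesium phenoxide then adds to D6 in a six-membered exo closure that forms ring C; attack at D5 would need a seven-membered ring, so the tether, not the nearly equal inductive pull of the two flanking oxygens, fixes the regiochemistry. The arylmagnesium 24 left at D5 sits between two oxygens, should be stable at low temperature, and is iodinated by I2, which returns the halogen to the carbon that will carry the furan C–C bond. The closest known reaction types are aryne generation from 2-iodoaryl 4-chlorobenzenesulfonates by iodine–magnesium exchange with addition of magnesium thiolates or amides and electrophilic quench, and intramolecular phenoxide–aryne cyclisation from other aryne precursors; their combination with an oxygen nucleophile in a ring-closing mode is the untested part. No stereocentre is formed. The step needs the phenoxide, not the Grignard reagent, to add to the aryne; this is secured by using exactly two equivalents, so that no free iPrMgCl remains when the aryne forms, and by 21 having a single acidic proton.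

Step 13
Reactants: 25 7-(benzyloxy)-1-(3,5-dimethoxyphenoxy)-6-iodo-2,4,9-trimethoxydibenzo[b,e][1,4]dioxine
Product: 26 1-(3,5-dimethoxyphenoxy)-6-iodo-2,4,9-trimethoxydibenzo[b,e][1,4]dioxin-7-ol
Conditions: BCl3, C6HMe5, CH2Cl2, −78 °C
Reagents that add atoms: none
Why: Lewis acid debenzylation with a cation scavenger; at low temperature BCl3 should cleave the benzyl aryl ether while aryl methyl ethers, diaryl ethers and the aryl iodide, which hydrogenolysis would remove, are kept.

Step 14
Reactants: 26 1-(3,5-dimethoxyphenoxy)-6-iodo-2,4,9-trimethoxydibenzo[b,e][1,4]dioxin-7-ol; 27 3,5-dimethoxyphenylboronic acid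
Product: 28 1,7-bis(3,5-dimethoxyphenoxy)-6-iodo-2,4,9-trimethoxydibenzo[b,e][1,4]dioxine
Conditions: 27 (2.0 equiv), Cu(OAc)2 (1.5 equiv), pyridine, 4 Å MS, CH2Cl2, air, rt
Reagents that add atoms: none
Why: Chan–Lam oxidative etherification of a phenol with an arylboronic acid; the aryl group is transferred from boron to divalent copper and the C–O bond forms by reductive elimination at room temperature, with no low-valent metal present to insert into the neighbouring C–I bond. Ortho-iodophenols are an established substrate class for this coupling, and the D4 hydroxyl has only one ortho substituent.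

Step 15
Reactants: 28 1,7-bis(3,5-dimethoxyphenoxy)-6-iodo-2,4,9-trimethoxydibenzo[b,e][1,4]dioxine
Product: 29 hepta-O-methyl ether of the target (rings A to F complete; every hydroxyl as its methyl ether)
Conditions: Pd(OAc)2 (5 mol %), PCy3·HBF4 (10 mol %), K2CO3, PivOH (30 mol %), DMA, 110 °C
Reagents that add atoms: none
Why: Pd(OAc)2-catalysed intramolecular direct arylation of a 2-iodo diaryl ether, a known route to dibenzofurans: oxidative addition into the C–I bond, carboxylate-assisted concerted metalation–deprotonation at an ortho C–H of the neighbouring aryloxy ring, and C–C reductive elimination close the furan. Only the ring on the D4 oxygen can reach the palladium at D5, and its two ortho positions are equivalent, so a single furan should result.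

Step 16
Reactants: 29 hepta-O-methyl ether of the target
Product: 30 target CNP0256302.0 (the free heptaphenol)
Conditions: BBr3 (excess), CH2Cl2, −78 °C to rt; MeOH, then H2O, under argon
Reagents that add atoms: none
Why: Lewis acid cleavage of aryl methyl ethers with BBr3; diaryl ether, dioxin and furan C–O bonds are inert to it, so only the seven methyl groups should be lost.

## Compound list

1 | 2,4-dihydroxy-6-methoxybenzaldehyde | O=Cc1c(O)cc(O)cc1OC | starting material
2 | 4-(benzyloxy)-2-hydroxy-6-methoxybenzaldehyde | O=Cc1c(O)cc(OCc2ccccc2)cc1OC | intermediate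
3 | 4-(benzyloxy)-2-hydroxy-3-iodo-6-methoxybenzaldehyde | O=Cc1c(O)c(I)c(OCc2ccccc2)cc1OC | intermediate
4 | 4-chlorobenzenesulfonyl chloride | O=S(=O)(Cl)c1ccc(Cl)cc1 | starting material
5 | 3-(benzyloxy)-6-formyl-2-iodo-5-methoxyphenyl 4-chlorobenzenesulfonate | O=Cc1c(OS(=O)(=O)c2ccc(Cl)cc2)c(I)c(OCc2ccccc2)cc1OC | intermediate
6 | 4-(benzyloxy)-2-[(4-chlorophenyl)sulfonyloxy]-3-iodo-6-methoxyphenyl formate | O=COc1c(OS(=O)(=O)c2ccc(Cl)cc2)c(I)c(OCc2ccccc2)cc1OC | intermediate
7 | 3-(benzyloxy)-6-hydroxy-2-iodo-5-methoxyphenyl 4-chlorobenzenesulfonate | Oc1c(OS(=O)(=O)c2ccc(Cl)cc2)c(I)c(OCc2ccccc2)cc1OC | intermediate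
8 | 1-fluoro-3,5-dimethoxybenzene | COc1cc(F)cc(OC)c1 | starting material
9 | 2-fluoro-4,6-dimethoxybenzene-1,3-dicarbaldehyde | COc1cc(OC)c(C=O)c(F)c1C=O | intermediate
10 | 3-(benzyloxy)-6-(2,6-diformyl-3,5-dimethoxyphenoxy)-2-iodo-5-methoxyphenyl 4-chlorobenzenesulfonate | COc1cc(OCc2ccccc2)c(I)c(OS(=O)(=O)c2ccc(Cl)cc2)c1Oc1c(C=O)c(OC)cc(OC)c1C=O | intermediate
11 | 2-[4-(benzyloxy)-2-[(4-chlorophenyl)sulfonyloxy]-3-iodo-6-methoxyphenoxy]-4,6-dimethoxy-1,3-phenylene diformate | COc1cc(OCc2ccccc2)c(I)c(OS(=O)(=O)c2ccc(Cl)cc2)c1Oc1c(OC=O)c(OC)cc(OC)c1OC=O | intermediate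
12 | 3-(benzyloxy)-6-(2,6-dihydroxy-3,5-dimethoxyphenoxy)-2-iodo-5-methoxyphenyl 4-chlorobenzenesulfonate | COc1cc(OCc2ccccc2)c(I)c(OS(=O)(=O)c2ccc(Cl)cc2)c1Oc1c(O)c(OC)cc(OC)c1O | intermediate
13 | 3,5-dimethoxyphenol | COc1cc(O)cc(OC)c1 | starting material
14 | 3,5-dimethoxyphenyl isopropylcarbamate | COc1cc(OC)cc(OC(=O)NC(C)C)c1 | intermediate
15 | 3,5-dimethoxyphenyl N-(tert-butyldimethylsilyl)-N-isopropylcarbamate | COc1cc(OC)cc(OC(=O)N(C(C)C)[Si](C)(C)C(C)(C)C)c1 | intermediate
16 | 3,5-dimethoxy-2-(trimethylsilyl)phenyl N-(tert-butyldimethylsilyl)-N-isopropylcarbamate | COc1cc(OC)c([Si](C)(C)C)c(OC(=O)N(C(C)C)[Si](C)(C)C(C)(C)C)c1 | intermediate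
17 | 3,5-dimethoxy-2-(trimethylsilyl)phenyl isopropylcarbamate | COc1cc(OC)c([Si](C)(C)C)c(OC(=O)NC(C)C)c1 | intermediate
18 | 3,5-dimethoxy-2-(trimethylsilyl)phenol | COc1cc(OC)c([Si](C)(C)C)c(O)c1 | intermediate
19 | 3,5-dimethoxy-2-(trimethylsilyl)phenyl trifluoromethanesulfonate | COc1cc(OC)c([Si](C)(C)C)c(OS(=O)(=O)C(F)(F)F)c1 | intermediate
20 | 3,5-dimethoxybenzyne (1,2-didehydro-3,5-dimethoxybenzene) | COC1=CC(OC)=CC#C1 | intermediate
21 | 3-(benzyloxy)-6-[2-(3,5-dimethoxyphenoxy)-6-hydroxy-3,5-dimethoxyphenoxy]-2-iodo-5-methoxyphenyl 4-chlorobenzenesulfonate | COc1cc(OC)cc(Oc2c(OC)cc(OC)c(O)c2Oc2c(OC)cc(OCc3ccccc3)c(I)c2OS(=O)(=O)c2ccc(Cl)cc2)c1 | intermediate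
22 | chloromagnesium phenoxide of 21 with chloromagnesium in place of iodine at D5 | COc1cc(OC)cc(Oc2c(OC)cc(OC)c(O[Mg]Cl)c2Oc2c(OC)cc(OCc3ccccc3)c([Mg]Cl)c2OS(=O)(=O)c2ccc(Cl)cc2)c1 | intermediate
23 | D5–D6 aryne of ring D carrying the B5 chloromagnesium phenoxide | COc1cc(OC)cc(Oc2c(OC)cc(OC)c(O[Mg]Cl)c2OC2=C(OC)C=C(OCc3ccccc3)C#C2)c1 | intermediate
24 | 7-(benzyloxy)-1-(3,5-dimethoxyphenoxy)-2,4,9-trimethoxydibenzo[b,e][1,4]dioxin-6-ylmagnesium chloride | COc1cc(OC)cc(Oc2c(OC)cc(OC)c3c2Oc2c(OC)cc(OCc4ccccc4)c([Mg]Cl)c2O3)c1 | intermediate
25 | 7-(benzyloxy)-1-(3,5-dimethoxyphenoxy)-6-iodo-2,4,9-trimethoxydibenzo[b,e][1,4]dioxine | COc1cc(OC)cc(Oc2c(OC)cc(OC)c3c2Oc2c(OC)cc(OCc4ccccc4)c(I)c2O3)c1 | intermediate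
26 | 1-(3,5-dimethoxyphenoxy)-6-iodo-2,4,9-trimethoxydibenzo[b,e][1,4]dioxin-7-ol | COc1cc(OC)cc(Oc2c(OC)cc(OC)c3c2Oc2c(OC)cc(O)c(I)c2O3)c1 | intermediate
27 | 3,5-dimethoxyphenylboronic acid | COc1cc(OC)cc(B(O)O)c1 | starting material
28 | 1,7-bis(3,5-dimethoxyphenoxy)-6-iodo-2,4,9-trimethoxydibenzo[b,e][1,4]dioxine | COc1cc(OC)cc(Oc2c(OC)cc(OC)c3c2Oc2c(OC)cc(Oc4cc(OC)cc(OC)c4)c(I)c2O3)c1 | intermediate
29 | hepta-O-methyl ether of the target | COc1cc(OC)cc(Oc2c(OC)cc(OC)c3c2Oc2c(OC)cc4oc5cc(OC)cc(OC)c5c4c2O3)c1 | intermediate
30 | target CNP0256302.0 | Oc1cc(O)cc(Oc2c(O)cc(O)c3c2Oc2c(O)cc4oc5cc(O)cc(O)c5c4c2O3)c1 | target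

Total step count: 16. Longest linear sequence: 12 steps (1, 2, 3, 4, 6, 7, 11, 12, 13, 14, 15, 16).

## Least certain steps

Step 12 (key step). The hindered, weakly nucleophilic magnesium phenoxide may add too slowly, so that the aryne is consumed by the solvent or by a second arylmagnesium; the D5 arylmagnesium may also be protonated before iodination, which loses the handle. The fallback uses known chemistry only, sets out from 9 and returns at 29. 5,6-Dibromovanillin F1 (2,3-dibromo-4-hydroxy-5-methoxybenzaldehyde, from twofold bromination of vanillin) is joined to 9 by fluoride displacement (K2CO3, DMF) to give the trialdehyde F2. Threefold Baeyer–Villiger oxidation and methanolysis give the triol F3. Intramolecular Ullmann etherification (CuI, N,N-dimethylglycine, Cs2CO3, dioxane, 90 °C) closes ring C at D6, because closure at D5 would form a seven-membered ring, and gives the bromo dioxin diol F4 with bromine kept at D5. Both hydroxyls of F4 are arylated with 19 (2.2 equiv, CsF) to the bromo bis-aryl ether F5, which is cyclised in the same flask with Pd(OAc)2 and PCy3 to 29.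

Step 2. Iodination may be poorly regioselective, with attack between the benzyloxy and methoxy groups competing with attack next to the chelated hydroxyl. The fallback sets out from 2 and returns at 3. The phenol is protected (MOMCl, iPr2NEt) as the MOM ether F6. The aldehyde is masked in the flask as its α-amino alkoxide (lithium N,N,N′-trimethylethylenediamide); n-BuLi lithiates between the MOM and benzyl ethers (directed ortho-metalation, the acetal oxygen outranking methoxy) and I2 gives the iodide F7. HCl in MeOH removes the MOM group to give 3.

Step 5. The second formylation may stall on the deactivated mono-aldehyde, or some formylation may occur between the methoxy groups. The fallback sets out from 8 and returns at 9. Vilsmeier formylation (POCl3, DMF) gives the mono-aldehyde F8. The second formyl group is then introduced by directed ortho-metalation next to fluorine (aldehyde masked as its α-amino alkoxide, n-BuLi, −78 °C, then DMF), which gives 9.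

Step 6. Fluoride displacement by the doubly flanked, sulfonate-deactivated phenoxide may be slow, and at higher temperature the sulfonate may be transferred to the neighbouring oxygen or cleaved. The fallback sets out from 3 and returns at 10, and introduces the sulfonate after the ether. 3 is converted into its MOM ether F7 (the compound of the step 2 fallback). Baeyer–Villiger oxidation and methanolysis give the more nucleophilic phenol F9. Fluoride displacement on 9 gives the ether F10. HCl in MeOH frees the phenol F11, and sulfonylation with 4 gives 10.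

Step 11. Over-arylation to the bis-ether and incomplete conversion are likely, because the two hydroxyls react independently. The fallback sets out from 8 and returns at 21, and avoids the statistical step. Lithiation next to fluorine (LiTMP, −78 °C), borylation with B(OMe)3 and oxidation (H2O2) give 2-fluoro-4,6-dimethoxyphenol F12. Arylation with 19 and CsF gives the diaryl ether F13. A second lithiation between fluorine and methoxy, then DMF, gives the aldehyde F14. Fluoride displacement by 7 gives the mono-aldehyde F15. Baeyer–Villiger oxidation and methanolysis give 21.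

Step 15. C–H palladation into the crowded bay region may be slow, allowing reductive loss of iodine to compete, and accumulating iodide may slow catalyst turnover. The fallback sets out from 26 and returns at 29; it closes the furan from the oxygen side and thereby also bypasses the copper-promoted etherification of step 14. Suzuki coupling of 26 with 2,4-dimethoxyphenylboronic acid (Pd(OAc)2, SPhos, K3PO4, toluene–H2O, 80 °C) gives the 2-arylphenol F16. Phenol-directed Pd(OAc)2-catalysed C–H activation and C–O cyclisation (N-heterocyclic carbene ligand, sodium 2,4,6-trimethylbenzoate, K2CO3, air, 120 °C) at the only free ortho position of the new ring gives 29.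

## Further compounds

F1 | step 12 | 2,3-dibromo-4-hydroxy-5-methoxybenzaldehyde | O=Cc1cc(OC)c(O)c(Br)c1Br
F2 | step 12 | 2-(2,3-dibromo-4-formyl-6-methoxyphenoxy)-4,6-dimethoxybenzene-1,3-dicarbaldehyde | O=Cc1cc(OC)c(Oc2c(C=O)c(OC)cc(OC)c2C=O)c(Br)c1Br
F3 | step 12 | 2-(2,3-dibromo-4-hydroxy-6-methoxyphenoxy)-4,6-dimethoxybenzene-1,3-diol | Oc1cc(OC)c(Oc2c(O)c(OC)cc(OC)c2O)c(Br)c1Br
F4 | step 12 | 6-bromo-2,4,9-trimethoxydibenzo[b,e][1,4]dioxine-1,7-diol | COc1cc(OC)c2c(c1O)Oc1c(OC)cc(O)c(Br)c1O2
F5 | step 12 | 6-bromo-1,7-bis(3,5-dimethoxyphenoxy)-2,4,9-trimethoxydibenzo[b,e][1,4]dioxine | COc1cc(OC)cc(Oc2c(OC)cc(OC)c3c2Oc2c(OC)cc(Oc4cc(OC)cc(OC)c4)c(Br)c2O3)c1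
F6 | step 2 | 4-(benzyloxy)-2-methoxy-6-(methoxymethoxy)benzaldehyde | O=Cc1c(OC)cc(OCc2ccccc2)cc1OCOC
F7 | step 2 | 4-(benzyloxy)-3-iodo-6-methoxy-2-(methoxymethoxy)benzaldehyde | O=Cc1c(OC)cc(OCc2ccccc2)c(I)c1OCOC
F8 | step 5 | 2-fluoro-4,6-dimethoxybenzaldehyde | COc1cc(OC)c(C=O)c(F)c1
F9 | step 6 | 4-(benzyloxy)-3-iodo-6-methoxy-2-(methoxymethoxy)phenol | Oc1c(OC)cc(OCc2ccccc2)c(I)c1OCOC
F10 | step 6 | 2-[4-(benzyloxy)-3-iodo-6-methoxy-2-(methoxymethoxy)phenoxy]-4,6-dimethoxybenzene-1,3-dicarbaldehyde | COCOc1c(I)c(OCc2ccccc2)cc(OC)c1Oc1c(C=O)c(OC)cc(OC)c1C=O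
F11 | step 6 | 2-[4-(benzyloxy)-2-hydroxy-3-iodo-6-methoxyphenoxy]-4,6-dimethoxybenzene-1,3-dicarbaldehyde | Oc1c(I)c(OCc2ccccc2)cc(OC)c1Oc1c(C=O)c(OC)cc(OC)c1C=O
F12 | step 11 | 2-fluoro-4,6-dimethoxyphenol | COc1cc(OC)c(O)c(F)c1
F13 | step 11 | 1-(3,5-dimethoxyphenoxy)-2-fluoro-4,6-dimethoxybenzene | COc1cc(OC)cc(Oc2c(F)cc(OC)cc2OC)c1
F14 | step 11 | 3-(3,5-dimethoxyphenoxy)-2-fluoro-4,6-dimethoxybenzaldehyde | COc1cc(OC)cc(Oc2c(F)c(C=O)c(OC)cc2OC)c1
F15 | step 11 | 3-(benzyloxy)-6-[2-(3,5-dimethoxyphenoxy)-6-formyl-3,5-dimethoxyphenoxy]-2-iodo-5-methoxyphenyl 4-chlorobenzenesulfonate | COc1cc(OC)cc(Oc2c(OC)cc(OC)c(C=O)c2Oc2c(OC)cc(OCc3ccccc3)c(I)c2OS(=O)(=O)c2ccc(Cl)cc2)c1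
F16 | step 15 | 6-(2,4-dimethoxyphenyl)-1-(3,5-dimethoxyphenoxy)-2,4,9-trimethoxydibenzo[b,e][1,4]dioxin-7-ol | COc1cc(OC)cc(Oc2c(OC)cc(OC)c3c2Oc2c(OC)cc(O)c(-c4ccc(OC)cc4OC)c2O3)c1
A1 | alternative 1 | 5-ethoxy-2,3-diisopropoxybenzene-1,4-diol | Oc1cc(OCC)c(O)c(OC(C)C)c1OC(C)C
A2 | alternative 1 | 4-(1-ethoxyvinyl)-4-hydroxy-2,3-diisopropoxycyclobut-2-en-1-one (racemic) | CCOC(=C)C1(O)C(OC(C)C)=C(OC(C)C)C1=O
A3 | alternative 2 | hexa-O-methyl ether of the target with one ring A hydroxyl free | Oc1cc(OC)cc(Oc2c(OC)cc(OC)c3c2Oc2c(OC)cc4oc5cc(OC)cc(OC)c5c4c2O3)c1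
A4 | alternative 2 | (E)-2-nitrovinyl ether of the B1 phenol of the penta-O-methylated B–C–D–E–F core | [O-][N+](=O)/C=C/Oc1c(OC)cc(OC)c2c1Oc1c(OC)cc3oc4cc(OC)cc(OC)c4c3c1O2
A5 | alternative 2 | 1,1-dimethoxy-3-(trimethylsilyloxy)buta-1,3-diene | COC(OC)=CC(=C)O[Si](C)(C)C
A6 | alternative 3 | penta-O-methyl ether of the target with one ring F hydroxyl free and the other as its triisopropylsilyl ether | COc1cc(OC)cc(Oc2c(OC)cc(OC)c3c2Oc2c(OC)cc4oc5cc(O[Si](C(C)C)(C(C)C)C(C)C)cc(O)c5c4c2O3)c1
A7 | alternative 3 | benzofuran-2-yl diazomethyl ketone of the penta-O-methylated A–B–C–D–E core | COc1cc(OC)cc(Oc2c(OC)cc(OC)c3c2Oc2c(OC)cc4oc(C(=O)C=[N+]=[N-])cc4c2O3)c1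
A8 | alternative 3 | (triisopropylsilyloxy)ethyne | C#CO[Si](C(C)C)(C(C)C)C(C)C
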